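You cannot read either order off these runs, because alpha and delta both carry 0.60 equiv of reagent and 0.15 mol% of free catalyst . So here is a reckoning, not a measurement.

| flask | starting material | second substrate | reagent | free catalyst | impurity | remark |
|---|---|---|---|---|---|---|
| alpha | 0.20 M | 2 equiv | 0.60 equiv | 0.15 mol% | 92 µM | the very flask that is asked about, followed so far |
| delta | 0.20 M | 4 equiv | 0.60 equiv | 0.15 mol% | 92 µM | run made earlier |
| flask | 0.20 M | 2.00 equiv | 0.600 equiv | 0.15 mol% | 92 µM |  |

| run | time / h | target / % | starting material / % |
|---|---|---|---|
| alpha | 2.00 | 2.3 | 97.2 |
| alpha | 4.00 | 3.6 | 95.6 |
| alpha | 6.00 | 4.6 | 95.2 |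
| alpha | 8.00 | 5.8 | 93.7 |
| alpha | 10.0 | 7.7 | 92.3 |
| alpha | 12.0 | 8.6 | 90.9 |
| delta | 3.00 | 2.1 | 99.1 |
| delta | 8.00 | 3.5 | 95.8 |
| delta | 15.0 | 5.1 | 95.1 |
| delta | 25.0 | 6.7 | 92.6 |
| delta | 30.0 | 6.8 | 92.1 |
| delta | 40.0 | 9.1 | 91.8 |

(standard deviation of a reading: 0.5 percentage points)

- no earlier run changes the charge of free catalyst; that part of a forecast is a guess
- no earlier run changes the charge of reagent; that part of a forecast is a guess

- apparent order in reagent when 10 % of the starting material are converted (percent change of the rate of making target for one percent more reagent charged)
- apparent order in free catalyst when 10 % of the starting material are converted (percent change of the rate of making target for one percent more free catalyst charged)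

For the catalyst I would work with the poison share s, the impurity charged divided by the free catalyst charged. The charge is 300 µM against 92 µM of impurity, so s = 30.7 %. I assume each impurity molecule removes one catalyst. The rate then follows the working part, the charge minus the impurity. One percent more charge lands whole on that smaller part, so the apparent order is 1.44, one divided by one minus s. Delta has the same share, 30.7 %, yet its readings show target made more slowly than in alpha, and the charge in which the two runs differ is the second substrate, 4 equiv against 2 equiv.

Your forecast is 0.6 in reagent and 1.25 in free catalyst. Its catalyst number lies between tight poisoning and the case “If it binds weakly, the order is about 1”. I stay with the tight case, 1.44, which is higher than the forecast. For the reagent I have no reckoning to set against yours.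

The flask gives 2.5 in reagent and 1.4 in free catalyst, so the reagent forecast is too low, and the catalyst forecast is right within the tolerance.

    reagent + catalyst intermediate A → free catalyst + target (k = 25000 /M/h)
    second substrate + free catalyst ⇌ catalyst intermediate B (K = 78.0 /M, k = 910 /M/h)
    free catalyst + impurity → spent catalyst (k = 33000 /M/h)
    reagent + catalyst intermediate B → free catalyst + second product (k = 700 /M/h)
    reagent ⇌ dormant form (K = 2.40, k = 5.30 /h)
    starting material + free catalyst ⇌ catalyst intermediate A (K = 1.60 /M, k = 700 /M/h)

In the flask after 2.50 d, spent catalyst stands at 30.7 % of the catalyst charged, beside s, and nearly all of the part one minus s is catalyst intermediate B, the resting state of the round. At that time the flask uses reagent in the step to second product at 2.6 times the rate of the step to target, and it holds 0.0834 M of second product against 0.0322 M of target.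

Readings and results are calculated with constants of no real substance; noise was put on by code.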